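**Strategy.** Ring A (C1–C5, C10 in eremophilane numbering) is not annulated but grown: the C4–C5 bond is disconnected, because the C3 oxygen, the C4 methyl stereocentre and the quaternary C5 together are the retron of a semipinacol ring enlargement. In one operation a 1,2-shift of the quaternary carbon turns a cyclopentanol into the cyclohexanone of ring A, forms C4 with inversion and keeps C5 intact. The precursor is a hydrindenone with a tertiary hydroxyl and an adjacent (R)-1-mesyloxyethyl branch, built on the commercial (S)-configured bicyclic enedione; its enone later supplies C10–H, the C9 oxygen and the C7 isopropenyl group of ring B.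

Key step: step 4

Remark: decalin positions are given in eremophilane numbering (C3 tiglate carbon, C4 secondary methyl, C5 angular methyl, C7 isopropenyl, C8 ketone, C9 senecioate carbon, C10 ring-fusion CH); the target is read as the (3R,4R,5R,7S,9S,10R) trans-decalin in which only the C5 methyl is axial.

Step 1
Reactants: 1 (7aS)-7a-methyl-2,3,7,7a-tetrahydro-1H-indene-1,5(6H)-dione; 2 ethyl vinyl ether
Product: 4 (1S,7aS)-1-acetyl-1-hydroxy-7a-methyl-1,2,3,6,7,7a-hexahydro-5H-inden-5-one, via enol ether adduct 3 (not isolated)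
Conditions: 2, t-BuLi, THF, −78 → 0 °C; CeCl3, −78 °C; then 1, −78 °C; then 1 M HCl, THF, 0 → 25 °C
Reagents that add atoms: water (SMILES: O)
Why: 1,2-addition of an acyl-anion equivalent (1-ethoxyvinyl organocerium) followed by enol ether hydrolysis: the weakly basic cerium reagent should add to the strained, non-conjugated cyclopentanone faster than to the less electrophilic enone, from the face opposite the angular methyl (1S, hydroxyl cis to the methyl), and dilute acid then unmasks the methyl ketone.

Step 2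
Reactants: 4 (1S,7aS)-1-acetyl-1-hydroxy-7a-methyl-1,2,3,6,7,7a-hexahydro-5H-inden-5-one
Product: 5 (1S,7aS)-1-hydroxy-1-[(1R)-1-hydroxyethyl]-7a-methyl-1,2,3,6,7,7a-hexahydro-5H-inden-5-one
Conditions: Zn(BH4)2, Et2O, −40 → −20 °C; aq. NH4Cl
Reagents that add atoms: none
Why: chelation-controlled ketone reduction: zinc should bridge the tertiary hydroxyl and the side-chain carbonyl, which both accelerates this reduction over that of the enone and exposes the carbonyl face flanked by the ring CH2 (away from the quaternary carbon), so that hydride delivery gives the (1R)-carbinol.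

Step 3
Reactants: 5 (1S,7aS)-1-hydroxy-1-[(1R)-1-hydroxyethyl]-7a-methyl-1,2,3,6,7,7a-hexahydro-5H-inden-5-one
Product: 6 (1R)-1-[(1S,7aS)-1-hydroxy-7a-methyl-5-oxo-2,3,5,6,7,7a-hexahydro-1H-inden-1-yl]ethyl methanesulfonate
Conditions: MsCl, Et3N, CH2Cl2, −20 °C
Reagents that add atoms: methanesulfonyl chloride (SMILES: CS(=O)(=O)Cl)
Why: selective O-sulfonylation: only the secondary hydroxyl should be mesylated, the tertiary hydroxyl next to the quaternary carbon being too hindered, and no stereocenter is touched.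

Step 4
Reactants: 6 (1R)-1-[(1S,7aS)-1-hydroxy-7a-methyl-5-oxo-2,3,5,6,7,7a-hexahydro-1H-inden-1-yl]ethyl methanesulfonate
Product: 7 (4aR,5R)-4a,5-dimethyl-4,4a,7,8-tetrahydronaphthalene-2,6(3H,5H)-dione
Conditions: Et2AlCl (2.5 equiv), CH2Cl2, −78 → −20 °C; 1 M HCl
Reagents that add atoms: none
Why: Et2AlCl converts the tertiary hydroxyl into an aluminium alkoxide and, as a Lewis acid, loosens the neighbouring mesylate, so that the ring bond from the quaternary methyl-bearing carbon (future C5), held anti-periplanar to the C–OMs bond, shifts to the side-chain carbon (future C4) while the carbinol carbon becomes the C3 ketone. The closest known reaction type is the organoaluminium-promoted semipinacol rearrangement of β-mesyloxy alcohols, together with the solvolytic ring enlargement of ring-fused 1-(1-sulfonyloxyethyl)cyclopentanols (D-homoannulation). Ring A is not closed by a cyclisation: the cyclopentane is enlarged by one carbon through a suprafacial 1,2-alkyl shift that exchanges the C3–C5 bond for the C4–C5 bond. C4 is formed with inversion at the mesylate carbon, so its configuration follows from the carbinol set in step 2, and C5 migrates with retention. The step needs migration of the quaternary carbon and not of the ring CH2, and it must outrun epoxide closure and elimination; the higher migratory aptitude of the fully substituted carbon, relief of cyclopentane strain and the non-basic aluminium medium should secure this.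

Step 5
Reactants: 7 (4aR,5R)-4a,5-dimethyl-4,4a,7,8-tetrahydronaphthalene-2,6(3H,5H)-dione
Product: 9 triethyl{[(4aS,5R,6R,8aS)-4a,5-dimethyl-6-(triethylsilyloxy)-3,4,4a,5,6,7,8,8a-octahydronaphthalen-2-yl]oxy}silane, via dilithium enolate alkoxide 8 (not isolated)
Conditions: Li, NH3/THF, t-BuOH (2 equiv), −78 → −33 °C; isoprene; then Et3SiCl, Et3N, THF, −78 → 0 °C
Reagents that add atoms: chlorotriethylsilane (SMILES: CC[Si](Cl)(CC)CC)
Why: Birch-type dissolving-metal reduction with enolate trapping: the enone is reduced to the lithium enolate with axial protonation at C10 giving the trans ring fusion, the C3 ketone is reduced under thermodynamic control to the equatorial (3R) alkoxide, and silylation fixes the enolate as the C8–C9 enol ether.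

Step 6
Reactants: 9 triethyl{[(4aS,5R,6R,8aS)-4a,5-dimethyl-6-(triethylsilyloxy)-3,4,4a,5,6,7,8,8a-octahydronaphthalen-2-yl]oxy}silane
Product: 11 (1S,4aR,5R,6R,8aR)-4a,5-dimethyl-1,6-bis(triethylsilyloxy)octahydronaphthalen-2(1H)-one, via silyloxy epoxide 10 (not isolated)
Conditions: mCPBA, NaHCO3, CH2Cl2, −20 → 0 °C
Reagents that add atoms: 3-chloroperoxybenzoic acid (SMILES: OOC(=O)c1cccc(Cl)c1)
Why: Rubottom oxidation: the peracid should epoxidise only the electron-rich enol ether, from the face opposite the axial C5 methyl that is 1,3 to C9, and silyl migration opens the epoxide to the equatorial (9S) silyloxy ketone.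

Step 7
Reactants: 11 (1S,4aR,5R,6R,8aR)-4a,5-dimethyl-1,6-bis(triethylsilyloxy)octahydronaphthalen-2(1H)-one; 12 2-bromopropene
Product: 14 (1S,3S,4aR,5R,6R,8aR)-1,6-dihydroxy-4a,5-dimethyl-3-(prop-1-en-2-yl)octahydronaphthalen-2(1H)-one, via bis-silyl isopropenyl ketone 13 (not isolated)
Conditions: LiN(SiMe3)2 (2.2 equiv), Pd2(dba)3 (dba = dibenzylideneacetone, 2.5 mol %), P(t-Bu)3 (6 mol %), toluene, 0 → 25 °C; AcOH, −78 °C; then HF·pyridine, pyridine, THF, 0 °C
Reagents that add atoms: none
Why: palladium-catalysed α-alkenylation of a ketone enolate followed by fluoride desilylation: the amide base should remove a C7 proton (the C9 methine is silyloxy-substituted and shielded), the alkenylpalladium species formed from zerovalent palladium and 12 couples at C7, and axial protonation of the resulting dienolate places the isopropenyl group equatorial (7S), away from the 1,3-related axial C5 methyl.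

Step 8
Reactants: 14 (1S,3S,4aR,5R,6R,8aR)-1,6-dihydroxy-4a,5-dimethyl-3-(prop-1-en-2-yl)octahydronaphthalen-2(1H)-one; 15 tiglic acid
Product: 16 (1R,2R,4aR,5S,7S,8aR)-5-hydroxy-1,8a-dimethyl-6-oxo-7-(prop-1-en-2-yl)decahydronaphthalen-2-yl (2E)-2-methylbut-2-enoate
Conditions: 15 (1.05 equiv), DCC, DMAP (cat.), CH2Cl2, −20 → 0 °C
Reagents that add atoms: none
Why: Steglich esterification under site control: the C3 hydroxyl should react faster than the C9 hydroxyl, which is hydrogen-bonded to and inductively deactivated by the adjacent ketone, so that one equivalent of the acyl donor at low temperature gives the C3 tiglate with the E double bond unchanged.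

Step 9
Reactants: 16 (1R,2R,4aR,5S,7S,8aR)-5-hydroxy-1,8a-dimethyl-6-oxo-7-(prop-1-en-2-yl)decahydronaphthalen-2-yl (2E)-2-methylbut-2-enoate; 17 senecioic acid
Product: 18 (1R,2R,4aR,5S,7S,8aR)-1,8a-dimethyl-5-[(3-methylbut-2-enoyl)oxy]-6-oxo-7-(prop-1-en-2-yl)decahydronaphthalen-2-yl (2E)-2-methylbut-2-enoate
Conditions: 17, DCC, DMAP, CH2Cl2, 0 → 25 °C
Reagents that add atoms: none
Why: Steglich esterification of the remaining α-ketol hydroxyl with senecioic acid under mild, weakly basic conditions that should leave the C7 and C9 stereocenters and the isopropenyl group untouched.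

**Compound list**

1 | (7aS)-7a-methyl-2,3,7,7a-tetrahydro-1H-indene-1,5(6H)-dione | C[C@]12CCC(=O)C=C1CCC2=O | starting material
2 | ethyl vinyl ether (ethoxyethene) | C=COCC | starting material
3 | (1S,7aS)-1-(1-ethoxyethenyl)-1-hydroxy-7a-methyl-1,2,3,6,7,7a-hexahydro-5H-inden-5-one (hydroxyl cis to the angular methyl) | C1C[C@]2(C)[C@](O)(C(=C)OCC)CCC2=CC1=O | intermediate
4 | (1S,7aS)-1-acetyl-1-hydroxy-7a-methyl-1,2,3,6,7,7a-hexahydro-5H-inden-5-one | C1C[C@]2(C)[C@](O)(C(C)=O)CCC2=CC1=O | intermediate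
5 | (1S,7aS)-1-hydroxy-1-[(1R)-1-hydroxyethyl]-7a-methyl-1,2,3,6,7,7a-hexahydro-5H-inden-5-one | C1C[C@]2(C)[C@](O)([C@@H](C)O)CCC2=CC1=O | intermediate
6 | (1R)-1-[(1S,7aS)-1-hydroxy-7a-methyl-5-oxo-2,3,5,6,7,7a-hexahydro-1H-inden-1-yl]ethyl methanesulfonate | C1C[C@]2(C)[C@](O)([C@@H](C)OS(C)(=O)=O)CCC2=CC1=O | intermediate
7 | (4aR,5R)-4a,5-dimethyl-4,4a,7,8-tetrahydronaphthalene-2,6(3H,5H)-dione (the two methyls cis) | C1C[C@]2(C)[C@@H](C)C(=O)CCC2=CC1=O | intermediate
8 | dilithium (4aS,5R,6R,8aS)-4a,5-dimethyl-3,4,4a,5,6,7,8,8a-octahydronaphthalene-2,6-bis(olate) (C8–C9 lithium enolate and C3 lithium alkoxide, trans-fused) | C1C[C@]2(C)[C@@H](C)[C@H](O[Li])CC[C@H]2C=C1O[Li] | intermediate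
9 | triethyl{[(4aS,5R,6R,8aS)-4a,5-dimethyl-6-(triethylsilyloxy)-3,4,4a,5,6,7,8,8a-octahydronaphthalen-2-yl]oxy}silane | C1C[C@]2(C)[C@@H](C)[C@H](O[Si](CC)(CC)CC)CC[C@H]2C=C1O[Si](CC)(CC)CC | intermediate
10 | oxirane across C8–C9 of 9, epoxide oxygen on the face opposite the C5 methyl, C8 still carrying the triethylsilyloxy group | C1C[C@]2(C)[C@@H](C)[C@H](O[Si](CC)(CC)CC)CC[C@H]2[C@@H]3O[C@]13O[Si](CC)(CC)CC | intermediate
11 | (1S,4aR,5R,6R,8aR)-4a,5-dimethyl-1,6-bis(triethylsilyloxy)octahydronaphthalen-2(1H)-one | C1C[C@]2(C)[C@@H](C)[C@H](O[Si](CC)(CC)CC)CC[C@H]2[C@H](O[Si](CC)(CC)CC)C1=O | intermediate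
12 | 2-bromopropene | CC(Br)=C | starting material
13 | (1S,3S,4aR,5R,6R,8aR)-4a,5-dimethyl-3-(prop-1-en-2-yl)-1,6-bis(triethylsilyloxy)octahydronaphthalen-2(1H)-one | C=C(C)[C@@H]1C[C@]2(C)[C@@H](C)[C@H](O[Si](CC)(CC)CC)CC[C@H]2[C@H](O[Si](CC)(CC)CC)C1=O | intermediate
14 | (1S,3S,4aR,5R,6R,8aR)-1,6-dihydroxy-4a,5-dimethyl-3-(prop-1-en-2-yl)octahydronaphthalen-2(1H)-one | C=C(C)[C@@H]1C[C@]2(C)[C@@H](C)[C@H](O)CC[C@H]2[C@H](O)C1=O | intermediate
15 | tiglic acid, (2E)-2-methylbut-2-enoic acid | C/C=C(\C)C(=O)O | starting material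
16 | (1R,2R,4aR,5S,7S,8aR)-5-hydroxy-1,8a-dimethyl-6-oxo-7-(prop-1-en-2-yl)decahydronaphthalen-2-yl (2E)-2-methylbut-2-enoate | C=C(C)[C@@H]1C[C@]2(C)[C@@H](C)[C@H](OC(=O)/C(C)=C/C)CC[C@H]2[C@H](O)C1=O | intermediate
17 | senecioic acid, 3-methylbut-2-enoic acid | CC(C)=CC(=O)O | starting material
18 | (1R,2R,4aR,5S,7S,8aR)-1,8a-dimethyl-5-[(3-methylbut-2-enoyl)oxy]-6-oxo-7-(prop-1-en-2-yl)decahydronaphthalen-2-yl (2E)-2-methylbut-2-enoate | C=C(C)[C@@H]1C[C@]2(C)[C@@H](C)[C@H](OC(=O)/C(C)=C/C)CC[C@H]2[C@H](OC(=O)C=C(C)C)C1=O | target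

**Step count and risks**

Total step count: 9. Longest linear sequence: 9 steps (1 → 18).

Steps most likely to fail:

Step 7. The palladium enolate may undergo β-hydride elimination instead of coupling, the enolate may equilibrate toward C9 before coupling, or the base may move the new double bond into conjugation with the ketone. The fallback replaces cross-coupling by aldol addition and dehydration. Setting out from compound 11, the lithium enolate (LiN(i-Pr)2, THF, −78 °C, then ZnCl2) would be added to acetone to give the aldol adduct F4. Its tertiary hydroxyl would then be eliminated toward a methyl group (SOCl2, pyridine, −20 °C). This returns to the route at compound 13, which is desilylated as in step 7.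

Step 8. Discrimination between the two secondary hydroxyls may be insufficient, so that acylation also occurs at C9 or twice. The fallback replaces site selection by orthogonal protection and sets out from compound 9.
- MeLi (THF, 0 °C) would cleave only the silyl enol ether, and the lithium enolate would be hydroxylated with 2-(phenylsulfonyl)-3-phenyloxaziridine (−78 °C) to the C9 hydroxy ketone F5, with the C3 triethylsilyl ether intact.
- Silylation (t-BuMe2SiOTf, 2,6-lutidine) would give the mixed bis-silyl ether F6.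
- Alkenylation with 12 as in step 7, without the fluoride stage, would give the isopropenyl ketone F7.
- Pyridinium p-toluenesulfonate in MeOH would remove only the triethylsilyl group to give the C3 alcohol F8.
- Esterification with 15 as in step 8 would give the silyl-protected tiglate F9.
- HF·pyridine would then free the C9 hydroxyl, returning to the route at compound 16.

Step 1. The organometallic reagent may add to, or deprotonate, the enone instead of reacting only at the cyclopentanone. The fallback masks the enone first. Setting out from compound 1, selective dithioketalisation of the conjugated carbonyl (ethane-1,2-dithiol, BF3·OEt2, AcOH) would give the enone dithiolane F1. Addition of 1-ethoxyvinyllithium would give the enol ether adduct F2, and dilute acid would hydrolyse it to the acetyl carbinol F3. Removal of the dithiolane (MeI, CaCO3, aqueous MeCN) would return to the route at compound 4.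

Further compounds
F1 | step 1 | (7a'S)-7a'-methyl-2',3',7',7a'-tetrahydrospiro[1,3-dithiolane-2,5'-inden]-1'(6'H)-one | C1C[C@]2(C)C(=O)CCC2=CC13SCCS3
F2 | step 1 | (1'S,7a'S)-1'-(1-ethoxyethenyl)-7a'-methyl-1',2',3',6',7',7a'-hexahydrospiro[1,3-dithiolane-2,5'-inden]-1'-ol | C1C[C@]2(C)[C@](O)(C(=C)OCC)CCC2=CC13SCCS3
F3 | step 1 | 1-[(1'S,7a'S)-1'-hydroxy-7a'-methyl-1',2',3',6',7',7a'-hexahydrospiro[1,3-dithiolane-2,5'-inden]-1'-yl]ethan-1-one | C1C[C@]2(C)[C@](O)(C(C)=O)CCC2=CC13SCCS3
F4 | step 7 | (1S,3S,4aR,5R,6R,8aR)-3-(2-hydroxypropan-2-yl)-4a,5-dimethyl-1,6-bis(triethylsilyloxy)octahydronaphthalen-2(1H)-one | CC(C)(O)[C@@H]1C[C@]2(C)[C@@H](C)[C@H](O[Si](CC)(CC)CC)CC[C@H]2[C@H](O[Si](CC)(CC)CC)C1=O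
F5 | step 8 | (1S,4aR,5R,6R,8aR)-1-hydroxy-4a,5-dimethyl-6-(triethylsilyloxy)octahydronaphthalen-2(1H)-one | C1C[C@]2(C)[C@@H](C)[C@H](O[Si](CC)(CC)CC)CC[C@H]2[C@H](O)C1=O
F6 | step 8 | (1S,4aR,5R,6R,8aR)-1-(tert-butyldimethylsilyloxy)-4a,5-dimethyl-6-(triethylsilyloxy)octahydronaphthalen-2(1H)-one | C1C[C@]2(C)[C@@H](C)[C@H](O[Si](CC)(CC)CC)CC[C@H]2[C@H](O[Si](C)(C)C(C)(C)C)C1=O
F7 | step 8 | (1S,3S,4aR,5R,6R,8aR)-1-(tert-butyldimethylsilyloxy)-4a,5-dimethyl-3-(prop-1-en-2-yl)-6-(triethylsilyloxy)octahydronaphthalen-2(1H)-one | C=C(C)[C@@H]1C[C@]2(C)[C@@H](C)[C@H](O[Si](CC)(CC)CC)CC[C@H]2[C@H](O[Si](C)(C)C(C)(C)C)C1=O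
F8 | step 8 | (1S,3S,4aR,5R,6R,8aR)-1-(tert-butyldimethylsilyloxy)-6-hydroxy-4a,5-dimethyl-3-(prop-1-en-2-yl)octahydronaphthalen-2(1H)-one | C=C(C)[C@@H]1C[C@]2(C)[C@@H](C)[C@H](O)CC[C@H]2[C@H](O[Si](C)(C)C(C)(C)C)C1=O
F9 | step 8 | (1R,2R,4aR,5S,7S,8aR)-5-(tert-butyldimethylsilyloxy)-1,8a-dimethyl-6-oxo-7-(prop-1-en-2-yl)decahydronaphthalen-2-yl (2E)-2-methylbut-2-enoate | C=C(C)[C@@H]1C[C@]2(C)[C@@H](C)[C@H](OC(=O)/C(C)=C/C)CC[C@H]2[C@H](O[Si](C)(C)C(C)(C)C)C1=O
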